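All runs stem from a simulated flask on assumed constants, and the scatter is random.

Slowness comes first: by 0.167 d the violet run read 26.0% of its substrate as activated form and ring, so these readings put substrate activation at about 1.56 d⁻¹ with the activator charge that the flask shares.

| flask | substrate | activator | remark | time |
|---|---|---|---|---|
| violet | 0.067 M | 0.11 M | run made earlier |  |
| blue | 0.15 M | 0.11 M | run made earlier |  |
| grey | 0.10 M | 0.055 M | run made earlier |  |
| flask | 0.10 M | 0.110 M |  | 15 d |

| run | time / d | activated form / % | ring / % |
|---|---|---|---|
| violet | 0.167 | 17 | 9 |
| violet | 0.625 | 9 | 33 |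
| violet | 3.00 | 2 | 37 |
| violet | 15.0 | 0 | 2 |
| blue | 0.167 | 13 | 6 |
| blue | 0.625 | 7 | 28 |
| blue | 3.00 | 0 | 24 |
| blue | 15.0 | 0 | 2 |
| grey | 0.167 | 11 | 5 |
| grey | 0.625 | 8 | 17 |
| grey | 3.00 | 2 | 19 |
| grey | 15.0 | 0 | 0 |

(scatter of a reading: 2 percentage points)

- the earlier runs were read with a standard deviation of 2 percentage points

1. the moment within 15 d at which there is most activated form
2. the amount of activated form, in percent of the substrate charged, at that time

In the flask's first instants, activated form rises from nothing at about that pace. In the reckoning here, each activated molecule then stands at a fork: it closes to ring or leaves by an unseen path. At the top, making equals using, so the activated fraction equals substrate fraction left times activator fraction left, divided by the ratio of the rate constant for leaving, by both branches of the fork together, to the rate constant for activation. Taking the first readings as a rough stand-in for the top and counting visible forms alone, this reckoning gives 3.66 for violet and 4.62 for blue, so the readings put it higher with more substrate. Interpolated to the flask, the drain ratio R is 4.04. Treating the chain as two first-order steps, the top stands at R to the power −R/(R − 1), or 15.6%, at 0.295 d. Past the top, with R above one, this reckoning makes activation the rate-limiting step, and activated form trails its supply down. Much later, violet's ring fades from 37% at 3.00 d to 2% at 15.0 d.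

The forecast gave 0.2 d (0.08 d to 0.35 d) and 16% (13% to 20%), holding that “the 0.167 d reading sits almost at the top”; the reckoning here puts the top later.

The flask tops at 0.273 d with 15.0%.

    substrate + activator → activated form (k = 1.73 × 10⁻⁴ M⁻¹ s⁻¹)
    activated form → ring (k = 4.92 × 10⁻⁵ s⁻¹)
    substrate + activated form → open dimer (k = 1.63 × 10⁻⁴ M⁻¹ s⁻¹)
    ring → over-reaction product (k = 4.33 × 10⁻⁶ s⁻¹)
    activator → decomposition product (k = 6.21 × 10⁻⁹ s⁻¹)

Against the flask's top, the reckoning with R gave 15.6% at 0.295 d. The neighbouring flask charged with 0.025 M of substrate keeps the activator charge, and the line through violet and blue, carried beyond its readings, gives it R = 3.18, lower than the flask's. The same power then gives a top of 18.5%. That neighbouring flask reaches 19.4%, above the flask's 15.0%.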